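The route rests on opening the 14-membered carbocycle at C12–C13, where the saturated C13–C14 bridge from the ring-fusion stereocentre C1 meets the sp2 carbon C12 of the C11=C12 alkene; this bridge is a hydroborated vinyl group in disguise. In one operation, 9-BBN hydroboration of a C1 vinyl group and palladium-catalysed B-alkyl Suzuki–Miyaura coupling with an (E)-C12 alkenyl iodide form C12–C13 and close the carbocycle without creating or endangering any stereocentre. The precursor is an open-chain trans-4-vinyl-5-alkenyl γ-butyrolactone carrying the C9 silyl ether and the three E alkenes, built linearly from geranyl acetate; the vinyl group also serves to fix C1 trans to C2.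

Key step: step 10

Atom labels (cembrane numbering): C1 and C2 are the ring-fusion carbons (C2 bears the lactone oxygen); C3=C4, C7=C8 and C11=C12 are the ring alkenes; C9 bears the acetate; C15, C16 and C17 are the lactone α-carbon, carbonyl carbon and exocyclic methylene carbon.

Assumption: in steps 2 and 7 the catalyst enantiomers named are those expected, by analogy with aryl and alkenyl aldehydes, to deliver the carbon nucleophile to the Re face of each enal; the sense would be confirmed by Mosher ester analysis, the mirror-image catalyst being equally available.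

Step 1
Reactants: 1 geranyl acetate
Product: 2 (2E,6E)-3,7-dimethyl-8-oxoocta-2,6-dien-1-yl acetate
Conditions: SeO2 (1.1 equiv), EtOH, reflux
Reagents that add atoms: selenium dioxide, O=[Se]=O
Why: Riley allylic oxidation (ene reaction then [2,3]-sigmatropic shift) attacks the electron-richer, acetate-remote trisubstituted alkene at its (E)-methyl group and, in refluxing ethanol, should carry the allylic alcohol on to the (E)-enal, which is the C9 aldehyde of the C2–C9 unit.

Step 2
Reactants: 2 (2E,6E)-3,7-dimethyl-8-oxoocta-2,6-dien-1-yl acetate; 3 allenylboronic acid pinacol ester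
Product: 5 (2E,6E,8R)-8-hydroxy-3,7-dimethylundeca-2,6-dien-10-yn-1-yl acetate, via pinacol borate ester 4 (not isolated)
Conditions: (R)-TRIP phosphoric acid (5 mol %), 4 Å MS, toluene, 0 °C; aq. NaHCO3 work-up
Reagents that add atoms: none
Why: Chiral phosphoric acid-catalysed propargylboration passes through a closed six-membered SE2′ transition state in which the acid binds the boronate oxygen and the formyl hydrogen, so the allenyl γ-carbon should add to the Re face of the enal and set the C9 carbinol centre (R; C8 of this chain), the borate ester being hydrolysed on work-up.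

Step 3
Reactants: 5 (2E,6E,8R)-8-hydroxy-3,7-dimethylundeca-2,6-dien-10-yn-1-yl acetate
Product: 6 (2E,6E,8R)-8-(tert-butyldimethylsilyloxy)-3,7-dimethylundeca-2,6-dien-10-yn-1-yl acetate
Conditions: TBSCl, imidazole, DMF, rt
Reagents that add atoms: tert-butyldimethylsilyl chloride (TBSCl), CC(C)(C)[Si](C)(C)Cl
Why: Standard imidazole-mediated silylation of a secondary alcohol masks the C9 hydroxyl group for all later organometallic steps and leaves the primary acetate untouched.

Step 4
Reactants: 6 (2E,6E,8R)-8-(tert-butyldimethylsilyloxy)-3,7-dimethylundeca-2,6-dien-10-yn-1-yl acetate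
Product: 8 (2E,6E,8R)-8-(tert-butyldimethylsilyloxy)-3,7-dimethyldodeca-2,6-dien-10-yn-1-ol, via dilithio alkoxide–acetylide 7 (not isolated)
Conditions: MeLi (3.3 equiv), THF, −78 → 0 °C; then MeI (3 equiv), 0 °C → rt; H2O
Reagents that add atoms: iodomethane (MeI), CI
Why: Methyllithium cleaves the acetate by double addition and deprotonates the terminal alkyne, and the lithium acetylide, far more nucleophilic towards iodomethane in THF than the lithium alkoxides, is C-methylated (acetylide alkylation) to place the future C12 methyl group.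

Step 5
Reactants: 8 (2E,6E,8R)-8-(tert-butyldimethylsilyloxy)-3,7-dimethyldodeca-2,6-dien-10-yn-1-ol
Product: 10 (2E,6E,8R,10E)-8-(tert-butyldimethylsilyloxy)-11-iodo-3,7-dimethyldodeca-2,6,10-trien-1-ol, via alkenylzirconocene chloride 9 (not isolated)
Conditions: Cp2Zr(H)Cl (3 equiv), THF, 45 °C; then I2, THF, 0 °C
Reagents that add atoms: iodine, II
Why: Hydrozirconation–iodination adds Zr–H syn across the 2-alkyne, equilibration with excess reagent placing zirconium on the less hindered methyl-bearing carbon C12, and iodinolysis with retention gives the (E)-alkenyl iodide; one equivalent of reagent is spent on the free hydroxyl group and the trisubstituted alkenes are inert.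

Step 6
Reactants: 10 (2E,6E,8R,10E)-8-(tert-butyldimethylsilyloxy)-11-iodo-3,7-dimethyldodeca-2,6,10-trien-1-ol
Product: 11 (2E,6E,8R,10E)-8-(tert-butyldimethylsilyloxy)-11-iodo-3,7-dimethyldodeca-2,6,10-trienal
Conditions: MnO2 (excess), CH2Cl2, rt
Reagents that add atoms: none
Why: Heterogeneous allylic oxidation on MnO2 converts the primary allylic alcohol into the (E)-enal (the C2 aldehyde) without touching the silyl ether, the alkenyl iodide or the alkene geometries.

Step 7
Reactants: 11 (2E,6E,8R,10E)-8-(tert-butyldimethylsilyloxy)-11-iodo-3,7-dimethyldodeca-2,6,10-trienal; 12 ethyl propiolate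
Product: 13 ethyl (4S,5E,9E,11R,13E)-11-(tert-butyldimethylsilyloxy)-4-hydroxy-14-iodo-6,10-dimethylpentadeca-5,9,13-trien-2-ynoate
Conditions: Me2Zn (3 equiv), (R,R)-ProPhenol (20 mol %), Ph3PO (40 mol %), toluene, 0–4 °C; aq. work-up
Reagents that add atoms: none
Why: Catalytic asymmetric alkynylation, in which the zinc alkynylide formed from the propiolate and Me2Zn is delivered inside the dinuclear zinc–ProPhenol complex, should add to the Re face of the enal and set the C2 carbinol centre (4S in this chain) under catalyst control, the remote C9 centre exerting no influence.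

Step 8
Reactants: 13 ethyl (4S,5E,9E,11R,13E)-11-(tert-butyldimethylsilyloxy)-4-hydroxy-14-iodo-6,10-dimethylpentadeca-5,9,13-trien-2-ynoate
Product: 15 (5R)-5-[(1E,5E,7R,9E)-7-(tert-butyldimethylsilyloxy)-10-iodo-2,6-dimethylundeca-1,5,9-trien-1-yl]furan-2(5H)-one, via (Z)-γ-hydroxy enoate 14 (not isolated)
Conditions: H2 (1 atm), Pd/CaCO3–Pb(OAc)2 (Lindlar catalyst), quinoline, EtOAc, rt; then PPTS (cat.), CH2Cl2, rt
Reagents that add atoms: none
Why: cis-Selective semihydrogenation of the ynoate on lead-poisoned palladium (Lindlar reduction) gives the (Z)-γ-hydroxy enoate, which lactonises by acid-catalysed transesterification to the butenolide; quinoline and control of hydrogen uptake are expected to spare the trisubstituted alkenes and the alkenyl iodide, and C2 is untouched.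

Step 9
Reactants: 15 (5R)-5-[(1E,5E,7R,9E)-7-(tert-butyldimethylsilyloxy)-10-iodo-2,6-dimethylundeca-1,5,9-trien-1-yl]furan-2(5H)-one; 16 vinylmagnesium bromide
Product: 18 (4S,5R)-5-[(1E,5E,7R,9E)-7-(tert-butyldimethylsilyloxy)-10-iodo-2,6-dimethylundeca-1,5,9-trien-1-yl]-4-vinyldihydrofuran-2(3H)-one, via silyl ketene acetal 17 (not isolated)
Conditions: vinylMgBr (4 equiv), CuI (2 equiv), THF, −40 °C; then TMSCl (4 equiv), 15, −78 °C; aq. NH4Cl
Reagents that add atoms: none
Why: TMSCl-accelerated conjugate addition of the divinylcuprate to the butenolide places the vinyl group on C1 from the face opposite the C2 alkenyl substituent (1,2-induction in a five-membered ring), fixing C1 trans to C2, and the silyl ketene acetal is hydrolysed on work-up.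

Step 10
Reactants: 18 (4S,5R)-5-[(1E,5E,7R,9E)-7-(tert-butyldimethylsilyloxy)-10-iodo-2,6-dimethylundeca-1,5,9-trien-1-yl]-4-vinyldihydrofuran-2(3H)-one
Product: 20 (3aR,6E,9R,10E,14E,15aR)-9-(tert-butyldimethylsilyloxy)-6,10,14-trimethyl-3a,4,5,8,9,12,13,15a-octahydrocyclotetradeca[b]furan-2(3H)-one, via alkylborane 19 (not isolated)
Conditions: 9-BBN-H (1.5 equiv), THF, 0 °C → rt; then syringe-pump addition (10 h) to Pd(dppf)Cl2 (20 mol %), AsPh3 (40 mol %), Cs2CO3 (3 equiv), DMF/THF/H2O, 50 °C, final 0.002 M; pH 4 buffer work-up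
Reagents that add atoms: none
Why: 9-BBN-H adds anti-Markovnikov to the C13=C14 vinyl group, the only monosubstituted alkene, placing boron on C13; zerovalent palladium then inserts into the C12–I bond with retention, the base-activated borate hands the primary carbon C13 to palladium, and reductive elimination forms C12–C13. The closest known reaction type is the B-alkyl Suzuki–Miyaura macrocyclisation of ω-borylalkyl alkenyl iodides under the same Pd(dppf)Cl2/AsPh3/Cs2CO3 regime. The 14-membered carbocycle closes in the reductive elimination from a 15-membered alkyl(alkenyl)palladium chelate, both coupling carbons becoming ring members (an end-to-end cross-coupling closure, not a polar exo or endo attack). No stereocentre is formed: C1, C2 and C9 are spectators and the E geometry at C11=C12 is carried over from the iodide, so the closure cannot erode what the open chain holds. Chemoselectivity in the hydroboration is secured by the bulk of 9-BBN (the three trisubstituted alkenes and the lactone are inert at room temperature) and by keeping the exocyclic methylene C17 absent until later. Ring closure over oligomerisation is secured by slow addition to a dilute catalyst solution, and any lactone opened by aqueous carbonate should re-close on the mildly acidic work-up.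

Step 11
Reactants: 20 (3aR,6E,9R,10E,14E,15aR)-9-(tert-butyldimethylsilyloxy)-6,10,14-trimethyl-3a,4,5,8,9,12,13,15a-octahydrocyclotetradeca[b]furan-2(3H)-one
Product: 21 3-[(dimethylamino)methyl] derivative of 20 (C15 epimers; C1, C2 and C9 unchanged)
Conditions: LiN(iPr)2 (LDA, 1.2 equiv), THF, −78 °C; then Me2N=CH2 I (3 equiv), −78 °C → rt
Reagents that add atoms: dimethylmethyleneiminium iodide (Eschenmoser salt), C=[N+](C)C.[I-]
Why: Mannich-type α-aminomethylation: the lactone lithium enolate (deprotonation at C15 only, C1 and C2 not being epimerisable here) is trapped by the iminium salt, and the new C15 centre is irrelevant because it is destroyed in the next step.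

Step 12
Reactants: 21 3-[(dimethylamino)methyl] derivative of 20
Product: 23 (3aR,6E,9R,10E,14E,15aS)-9-(tert-butyldimethylsilyloxy)-6,10,14-trimethyl-3-methylidene-3a,4,5,8,9,12,13,15a-octahydrocyclotetradeca[b]furan-2(3H)-one, via trimethylammonium iodide 22 (not isolated)
Conditions: MeI (excess), MeOH, rt; then aq. NaHCO3, CH2Cl2, rt
Reagents that add atoms: none
Why: Exhaustive N-methylation followed by mild-base E1cB (Hofmann-type) elimination of trimethylamine should unveil the α-methylene lactone without exposing it to strong base.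

Step 13
Reactants: 23 (3aR,6E,9R,10E,14E,15aS)-9-(tert-butyldimethylsilyloxy)-6,10,14-trimethyl-3-methylidene-3a,4,5,8,9,12,13,15a-octahydrocyclotetradeca[b]furan-2(3H)-one
Product: 24 (3aR,6E,9R,10E,14E,15aS)-9-hydroxy-6,10,14-trimethyl-3-methylidene-3a,4,5,8,9,12,13,15a-octahydrocyclotetradeca[b]furan-2(3H)-one
Conditions: HF·pyridine, pyridine, THF, 0 °C → rt
Reagents that add atoms: none
Why: Buffered fluoride desilylation cleaves the secondary silyl ether while keeping the Michael-acceptor lactone away from alkoxide or unbuffered fluoride.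

Step 14
Reactants: 24 (3aR,6E,9R,10E,14E,15aS)-9-hydroxy-6,10,14-trimethyl-3-methylidene-3a,4,5,8,9,12,13,15a-octahydrocyclotetradeca[b]furan-2(3H)-one
Product: 25 (3aR,6E,9R,10E,14E,15aS)-6,10,14-trimethyl-3-methylidene-2-oxo-2,3,3a,4,5,8,9,12,13,15a-decahydrocyclotetradeca[b]furan-9-yl acetate (CNP0129197.1)
Conditions: Ac2O, pyridine, DMAP (cat.), CH2Cl2, 0 °C → rt
Reagents that add atoms: acetic anhydride, CC(=O)OC(C)=O
Why: DMAP-catalysed acylation of the secondary allylic alcohol proceeds at oxygen with retention at C9 and should deliver the target acetate.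

Compound list
1 | geranyl acetate | CC(C)=CCC/C(C)=C/COC(C)=O | starting material
2 | (2E,6E)-3,7-dimethyl-8-oxoocta-2,6-dien-1-yl acetate | O=C/C(C)=C/CC/C(C)=C/COC(C)=O | intermediate
3 | allenylboronic acid pinacol ester | C=C=CB1OC(C)(C)C(C)(C)O1 | starting material
4 | pinacol borate ester of alcohol 5 (O–B bond at C9) | C#CC[C@@H](OB1OC(C)(C)C(C)(C)O1)/C(C)=C/CC/C(C)=C/COC(C)=O | intermediate (not isolated)
5 | (2E,6E,8R)-8-hydroxy-3,7-dimethylundeca-2,6-dien-10-yn-1-yl acetate | C#CC[C@@H](O)/C(C)=C/CC/C(C)=C/COC(C)=O | intermediate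
6 | (2E,6E,8R)-8-(tert-butyldimethylsilyloxy)-3,7-dimethylundeca-2,6-dien-10-yn-1-yl acetate | C#CC[C@@H](O[Si](C)(C)C(C)(C)C)/C(C)=C/CC/C(C)=C/COC(C)=O | intermediate
7 | dilithio derivative (lithium alkoxide and lithium acetylide) of the deacetylated terminal alkyne | [Li]C#CC[C@@H](O[Si](C)(C)C(C)(C)C)/C(C)=C/CC/C(C)=C/CO[Li] | intermediate (not isolated)
8 | (2E,6E,8R)-8-(tert-butyldimethylsilyloxy)-3,7-dimethyldodeca-2,6-dien-10-yn-1-ol | CC#CC[C@@H](O[Si](C)(C)C(C)(C)C)/C(C)=C/CC/C(C)=C/CO | intermediate
9 | (E)-alkenylzirconocene chloride (Cp2ZrCl on C12, trans to C10; primary oxygen bound to a second Cp2ZrCl unit; Cp drawn σ-bonded) | C/C(=C\C[C@@H](O[Si](C)(C)C(C)(C)C)/C(C)=C/CC/C(C)=C/CO[Zr](Cl)(C1C=CC=C1)C1C=CC=C1)[Zr](Cl)(C1C=CC=C1)C1C=CC=C1 | intermediate (not isolated)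
10 | (2E,6E,8R,10E)-8-(tert-butyldimethylsilyloxy)-11-iodo-3,7-dimethyldodeca-2,6,10-trien-1-ol | I/C(C)=C/C[C@@H](O[Si](C)(C)C(C)(C)C)/C(C)=C/CC/C(C)=C/CO | intermediate
11 | (2E,6E,8R,10E)-8-(tert-butyldimethylsilyloxy)-11-iodo-3,7-dimethyldodeca-2,6,10-trienal | I/C(C)=C/C[C@@H](O[Si](C)(C)C(C)(C)C)/C(C)=C/CC/C(C)=C/C=O | intermediate
12 | ethyl propiolate | C#CC(=O)OCC | starting material
13 | ethyl (4S,5E,9E,11R,13E)-11-(tert-butyldimethylsilyloxy)-4-hydroxy-14-iodo-6,10-dimethylpentadeca-5,9,13-trien-2-ynoate | I/C(C)=C/C[C@@H](O[Si](C)(C)C(C)(C)C)/C(C)=C/CC/C(C)=C/[C@H](O)C#CC(=O)OCC | intermediate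
14 | ethyl (2Z,4R,5E,9E,11R,13E)-11-(tert-butyldimethylsilyloxy)-4-hydroxy-14-iodo-6,10-dimethylpentadeca-2,5,9,13-tetraenoate | I/C(C)=C/C[C@@H](O[Si](C)(C)C(C)(C)C)/C(C)=C/CC/C(C)=C/[C@H](O)/C=C\C(=O)OCC | intermediate (not isolated)
15 | (5R)-5-[(1E,5E,7R,9E)-7-(tert-butyldimethylsilyloxy)-10-iodo-2,6-dimethylundeca-1,5,9-trien-1-yl]furan-2(5H)-one | O=C1C=C[C@@H](O1)/C=C(\C)CC/C=C(\C)[C@H](O[Si](C)(C)C(C)(C)C)C/C=C(\C)I | intermediate
16 | vinylmagnesium bromide | C=C[Mg]Br | starting material
17 | trimethylsilyl ketene acetal of lactone 18 (2-trimethylsilyloxy-4,5-dihydrofuran, ring substituents trans) | C[Si](C)(C)OC1=C[C@@H](C=C)[C@@H](O1)/C=C(\C)CC/C=C(\C)[C@H](O[Si](C)(C)C(C)(C)C)C/C=C(\C)I | intermediate (not isolated)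
18 | (4S,5R)-5-[(1E,5E,7R,9E)-7-(tert-butyldimethylsilyloxy)-10-iodo-2,6-dimethylundeca-1,5,9-trien-1-yl]-4-vinyldihydrofuran-2(3H)-one (trans-lactone, precursor of the key step) | O=C1C[C@@H](C=C)[C@@H](O1)/C=C(\C)CC/C=C(\C)[C@H](O[Si](C)(C)C(C)(C)C)C/C=C(\C)I | intermediate
19 | B-alkyl-9-BBN from 18 (C13 bound to boron; vinyl converted to 2-(9-borabicyclo[3.3.1]nonan-9-yl)ethyl) | O=C1C[C@@H](CCB2C3CCCC2CCC3)[C@@H](O1)/C=C(\C)CC/C=C(\C)[C@H](O[Si](C)(C)C(C)(C)C)C/C=C(\C)I | intermediate (not isolated)
20 | (3aR,6E,9R,10E,14E,15aR)-9-(tert-butyldimethylsilyloxy)-6,10,14-trimethyl-3a,4,5,8,9,12,13,15a-octahydrocyclotetradeca[b]furan-2(3H)-one (macrocyclic trans-lactone) | C1C(=O)O[C@H]2/C=C(\C)CC/C=C(\C)[C@H](O[Si](C)(C)C(C)(C)C)C/C=C(\C)CC[C@H]12 | intermediate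
21 | 3-[(dimethylamino)methyl] derivative of 20 (C15 epimers, centre left undefined) | CN(C)CC1C(=O)O[C@H]2/C=C(\C)CC/C=C(\C)[C@H](O[Si](C)(C)C(C)(C)C)C/C=C(\C)CC[C@H]12 | intermediate
22 | trimethylammonium iodide of 21 | C[N+](C)(C)CC1C(=O)O[C@H]2/C=C(\C)CC/C=C(\C)[C@H](O[Si](C)(C)C(C)(C)C)C/C=C(\C)CC[C@H]12.[I-] | intermediate (not isolated)
23 | (3aR,6E,9R,10E,14E,15aS)-9-(tert-butyldimethylsilyloxy)-6,10,14-trimethyl-3-methylidene-3a,4,5,8,9,12,13,15a-octahydrocyclotetradeca[b]furan-2(3H)-one | C=C1C(=O)O[C@H]2/C=C(\C)CC/C=C(\C)[C@H](O[Si](C)(C)C(C)(C)C)C/C=C(\C)CC[C@H]12 | intermediate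
24 | (3aR,6E,9R,10E,14E,15aS)-9-hydroxy-6,10,14-trimethyl-3-methylidene-3a,4,5,8,9,12,13,15a-octahydrocyclotetradeca[b]furan-2(3H)-one | C=C1C(=O)O[C@H]2/C=C(\C)CC/C=C(\C)[C@H](O)C/C=C(\C)CC[C@H]12 | intermediate
25 | (3aR,6E,9R,10E,14E,15aS)-6,10,14-trimethyl-3-methylidene-2-oxo-2,3,3a,4,5,8,9,12,13,15a-decahydrocyclotetradeca[b]furan-9-yl acetate (1R,2S,9R in cembrane numbering) | C=C1C(=O)O[C@H]2/C=C(\C)CC/C=C(\C)[C@H](OC(C)=O)C/C=C(\C)CC[C@H]12 | target

Total step count: 14
Longest linear sequence: 14 steps (1 to 25)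

Steps most likely to fail

Step 10. Intermolecular coupling may outrun ring closure, or the alkylborane may be lost by protodeboronation or β-hydride elimination before transmetalation. The fallback forms the same C12–C13 bond through an organozinc reagent under anhydrous conditions. Setting out from 18, the alkylborane 19 would be oxidised with NaBO3·4H2O (THF/H2O, rt, lactone-safe) to the primary alcohol F1. I2/PPh3/imidazole (CH2Cl2, 0 °C) would convert it into the primary iodide F2. Activated Zn dust in THF at 35 °C inserts only into the C(sp3)–I bond and would give the alkylzinc iodide F3. Slow addition of this reagent to Pd(PPh3)4 in THF/DMA at 50 °C would close the ring by an intramolecular Negishi coupling and rejoin the route at 20.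

Step 8. The C12–I bond may be cleaved reductively on the palladium surface, or the hydrogenation may run past the alkene stage. The fallback avoids hydrogenation and the butenolide altogether. Setting out from 13, NaAlH2(OCH2CH2OMe)2 in THF at −72 °C would reduce the γ-hydroxy ynoate trans-selectively (hydroxyl-directed hydroalumination) to the (E)-γ-hydroxy enoate F4. TESCl/imidazole would protect it as the triethylsilyl ether F5. Addition of (CH2=CH)2CuMgBr with TMSCl at −78 °C, which on γ-silyloxy (E)-enoates goes anti to the oxygen substituent, would give through the silyl ketene acetal F6 the β-vinyl ester F7. PPTS in MeOH would remove the triethylsilyl group selectively and lactonise, rejoining the route at 18.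

Step 7. Facial discrimination on a β,β-disubstituted enal may be insufficient, leaving C2 epimers that are hard to separate because C9 is remote. The fallback sets C2 by reagent-controlled reduction instead of catalytic addition. Setting out from 11, the lithium acetylide of 12 (LiN(SiMe3)2, THF, −78 °C) would add without facial control to give the C4-epimeric hydroxy ynoate F8. MnO2 would oxidise this doubly activated alcohol to the ynone F9. Midland reduction with (S)-Alpine-Borane, in which the alkynyl group acts as the small substituent, would return the 4S alcohol and rejoin the route at 13.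

Further compounds
F1 | step 10 | 4-(2-hydroxyethyl) analogue of lactone 18 (primary alcohol at C13) | O=C1C[C@@H](CCO)[C@@H](O1)/C=C(\C)CC/C=C(\C)[C@H](O[Si](C)(C)C(C)(C)C)C/C=C(\C)I
F2 | step 10 | 4-(2-iodoethyl) analogue of lactone 18 (primary iodide at C13) | O=C1C[C@@H](CCI)[C@@H](O1)/C=C(\C)CC/C=C(\C)[C@H](O[Si](C)(C)C(C)(C)C)C/C=C(\C)I
F3 | step 10 | alkylzinc iodide from F2 (zinc on C13) | O=C1C[C@@H](CC[Zn]I)[C@@H](O1)/C=C(\C)CC/C=C(\C)[C@H](O[Si](C)(C)C(C)(C)C)C/C=C(\C)I
F4 | step 8 | ethyl (2E,4R,5E,9E,11R,13E)-11-(tert-butyldimethylsilyloxy)-4-hydroxy-14-iodo-6,10-dimethylpentadeca-2,5,9,13-tetraenoate | CCOC(=O)/C=C/[C@@H](O)/C=C(\C)CC/C=C(\C)[C@H](O[Si](C)(C)C(C)(C)C)C/C=C(\C)I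
F5 | step 8 | triethylsilyl ether of F4 | CCOC(=O)/C=C/[C@@H](O[Si](CC)(CC)CC)/C=C(\C)CC/C=C(\C)[C@H](O[Si](C)(C)C(C)(C)C)C/C=C(\C)I
F6 | step 8 | ethyl trimethylsilyl ketene acetal of F7 (ketene acetal geometry undefined) | CCOC(O[Si](C)(C)C)=C[C@@H](C=C)[C@@H](O[Si](CC)(CC)CC)/C=C(\C)CC/C=C(\C)[C@H](O[Si](C)(C)C(C)(C)C)C/C=C(\C)I
F7 | step 8 | ethyl 3-vinyl-4-(triethylsilyloxy) ester (vinyl anti to the silyloxy group; open-chain form of 18) | CCOC(=O)C[C@@H](C=C)[C@@H](O[Si](CC)(CC)CC)/C=C(\C)CC/C=C(\C)[C@H](O[Si](C)(C)C(C)(C)C)C/C=C(\C)I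
F8 | step 7 | ethyl (5E,9E,11R,13E)-11-(tert-butyldimethylsilyloxy)-4-hydroxy-14-iodo-6,10-dimethylpentadeca-5,9,13-trien-2-ynoate (C4 epimers) | I/C(C)=C/C[C@@H](O[Si](C)(C)C(C)(C)C)/C(C)=C/CC/C(C)=C/C(O)C#CC(=O)OCC
F9 | step 7 | ethyl (5E,9E,11R,13E)-11-(tert-butyldimethylsilyloxy)-14-iodo-6,10-dimethyl-4-oxopentadeca-5,9,13-trien-2-ynoate | I/C(C)=C/C[C@@H](O[Si](C)(C)C(C)(C)C)/C(C)=C/CC/C(C)=C/C(=O)C#CC(=O)OCC
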